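Assumption: compounds 1, 2, 5, 8 and 18 are taken as purchasable. The alkene of 13–19 is written as E, the geometry expected from the elimination, although the route does not depend on it. The carbinol carbon of 11 and 12 and the acetal carbon of 14 and 15 are left undefined because both are removed later.

## Analysis of the target

Target 20 is a monocyclic lignan built on an oxolane (O1, C2–C5). C2 carries a 4-hydroxy-3-methoxyphenyl group, C3 a CH2O–(3-methylbutanoyl) arm, C4 a (4-hydroxy-3-methoxyphenyl)methyl group, and C5 is an unsubstituted OCH2. The three stereocentres are contiguous, (2S,3R,4R): the C2 aryl is trans to the C3 arm and the C3 arm is cis to the C4 benzyl group. The C2–O1 bond is a benzylic ether activated by a para oxygen, so it can ionise with acid (epimerisation, ring opening) and can be hydrogenolysed. The phenols are oxidisable and would compete in an acylation, and the primary ester tolerates neither hydride nor strong base. The hard points are the 3,4-cis relationship, which is the less stable arrangement and must be made kinetically next to a trans-2,3 pair, and the absolute configuration, for which there is no stereocentre outside the ring. The two aryl groups are identical but sit in different environments, so they must enter in distinguishable ways. The strategy rests on C5: as a CH2 between O1 and C4 it can be raised to the carboxyl level, which turns O1–C2–C3–C4–C5 into a γ-aryl butyrolactone and, with unsaturation between C3 and C4, into a furan-2(5H)-one. In that butenolide C2 is the γ-carbon and the only stereocentre, C3 is the electrophilic β-carbon that accepts the one-carbon arm, and C4 is the α-carbon whose enolate takes up the second aryl unit as an aldehyde.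

## Retrosynthetic reasoning

20 to 19. The last operation removes both phenol protecting groups and creates C4. Target 20 is traced to the dibenzyl benzylidene ester 19, in which the C4=CH(aryl) double bond and the two O-benzyl groups all respond to one catalytic hydrogenation. Keeping C4 trigonal until the end means the cis-3,4 relationship never has to survive base or Lewis acid. The forward step must deliver both hydrogen atoms to the ring face opposite the C3 arm and stop before the benzylic C2–O1 bond is cleaved.

19 to 17 and 18. The ester C–O bond is cut to alcohol 17 and acid chloride 18. At this stage both phenols are still benzyl ethers, so the primary hydroxyl is the only acylation site. Acylating before the hydrogenation also removes a free hydroxyl that could anchor the substrate to the catalyst surface on the wrong face, and it enlarges the arm that shields that face.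

17 to 15 through 16. Two functional-group changes are taken back together. The C–OH bond of the arm becomes a C–Si bond (the retron of a Tamao oxidation), because a silylmethyl group can be introduced as a carbon nucleophile and withstands the organometallic steps. The C5 methylene becomes the acetal carbon of acetate 15, to be reduced ionically by a silane. The silane intermediate 16 is not purified, since any ligand exchange at silicon during the Lewis acidic reduction is irrelevant to the oxidation.

15 to 13. The acetoxy acetal is traced to the lactone carbonyl of 13. The reduction and acetylation are run in one flask so that no free lactol appears. A free lactol could open to a hydroxy enal and bring a hydroxyl within reach of the alkoxysilane.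

13 to 11 through 12. The exocyclic C=C is traced to the aldol 11 by dehydration. This removes the α-carbon and carbinol stereocentres, which the aldol cannot be asked to control, and prepares C4 (target numbering) for the late hydrogenation.

11 to 7, 9 and 1 through 10. This is the main disconnection. It cuts the bond from the ring β-carbon to the silylmethyl carbon and the bond from the α-carbon to the benzylic carbon, leading to butenolide 7, Grignard reagent 9 and aldehyde 1. The cut is made here because both arms then arrive with their final carbon skeleton in one operation, and because the γ-aryl group of 7 is the only source of facial bias needed. The forward reaction must add the organocopper species derived from 9 anti to the aryl group and must not remove the acidic γ-hydrogen of 7. For that reason a stoichiometric homocuprate, to which 7 is added, is preferred to a catalytic amount of copper. With catalytic copper the free Grignard reagent and the accumulating enolate 10 would coexist with unreacted 7.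

7 to 6, then to 4 and 5. The ring C=C of 7 is opened by a ring-closing metathesis retron to the allyl acrylate 6, and the ester bond of 6 is cut to alcohol 4 and acid chloride 5. This reaches the butenolide in two neutral or mildly basic steps that do not touch the stereocentre.

4 to 3, then to 1 and 2; 9 to 8. The (S)-alcohol 4 is obtained from racemic 3 by an enzymatic kinetic resolution, and 3 from aldehyde 1 and vinyl Grignard reagent 2. An enzymatic acylation is preferred to an oxidative resolution with Lewis acidic titanium alkoxides because the electron-rich benzylic allylic alcohol ionises easily, and because the wanted (S)-enantiomer is simply the one that remains. Reagent 9 comes from chloride 8 by magnesium insertion. Aldehyde 1 is thus the source of both aryl groups.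

## Alternatives that were turned down

Alternative 1: The target is cut at C3–C4 (the bond joining two phenylpropanoid units) and at two benzylic C–O bonds, one of them temporary, leading back to a symmetric furofuran. In the forward key step, anodic one-electron oxidation of 5-bromoconiferyl alcohol A1 gives phenoxyl radicals that couple at their side-chain β-carbons. Each quinone methide is then captured by the hydroxymethyl group of the other half, which closes both oxolane rings of 5,5'-dibromopinoresinol A2. Hydrogenolysis over palladium would remove both bromine atoms and open one benzylic C–O bond to give lariciresinol A3, and an enzymatic acylation of the primary hydroxyl would give 20.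
- For: three or four steps and no protecting groups. The cis ring fusion and exo aryl groups of A2 translate directly into 2,3-trans and 3,4-cis. The bromine atoms block the ring position where radical coupling otherwise competes.
- Against: the radicals couple without any chiral influence, so A2 is racemic and a resolution is needed at the most advanced stage, with at least half of the material lost. Opening one of two equivalent benzylic ethers cannot be stopped cleanly and tends to run on to the second opening. Oxidative coupling also gives other dimers and oligomers.
- Comparison: this alternative is clearly stronger in step count. The chosen strategy offers in its place an absolute configuration fixed early at one centre and relayed by substrate control, and two aryl-bearing halves that enter as different reagents, so nothing has to be desymmetrised.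

Alternative 2: The oxolane is cut at C2–C3 and C4–C5, a three-atom C–O–C unit plus an alkene. In the forward key step, fluoride-induced 1,3-elimination from the α-chloro silylmethyl ether A5 gives a non-stabilised carbonyl ylide. The ylide adds across the C=C of the menthyloxy butenolide A4 on the face away from the menthyloxy group, giving the cis-fused bicyclic lactone A6 with the aryl group exo.
- For: the ring and all three ring stereocentres are made in one step, with auxiliary-controlled facial selectivity. The cis fusion corresponds to 3,4-cis and the exo aryl to 2,3-trans.
- Against: nothing in the substrates enforces the regiochemistry of the unsymmetrical dipole or its exo preference, and the ylide is short-lived. A6 also carries the wrong functionality on both arms. The acetal carbon on C4 must become CH2–aryl by unmasking, aryl-metal addition and deoxygenation of a benzylic alcohol beside the equally labile C2–O1 bond. The lactone carbonyl on C3 must be reduced separately to the CH2O arm. At least six further steps and a stoichiometric auxiliary are needed.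
- Comparison: this alternative is stronger in the stereochemical yield of its key step. The chosen key step fixes fewer lasting centres but delivers both arms with their final carbon skeleton, so only oxidation-level adjustments follow.

Alternative 3: The target is cut at C3–C4 and at the benzylic CH2–aryl bond, with the ring oxygen already attached to C2 as an allyl ether. In the forward key step, a low-valent nickel catalyst with a bipyridine ligand and a metallic reductant (or a cathode) reduces the N-hydroxyphthalimide ester A7. Loss of carbon dioxide gives the C3 radical, which closes 5-exo onto the allyl ether, and the resulting primary radical is arylated by the aryl–nickel species from aryl iodide A8 to give A9.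
- For: the route is convergent. The ring, the C3–C4 bond and the aryl–CH2 bond form at once, and A9 is about three steps (ether cleavage, acylation, debenzylation) from 20. The chair-like transition-state preferences of substituted hexenyl radicals point to the wanted 2,3-trans, 3,4-cis isomer.
- Against: C3 becomes a planar radical, so C3 and C4 both depend on one early transition state with small energy differences, and a diastereomer mixture is likely. Direct arylation of the uncyclised radical competes. A7 needs its own stereocontrolled synthesis, and two kinds of benzyl-type ether must be told apart.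
- Comparison: this alternative is stronger in convergence and in the length of its endgame. The chosen strategy sets each centre by the strong steric bias of a ring substituent next to the reacting carbon and uses a single type of protecting group.

Key step: step 6

## Route

Ar = 4-(benzyloxy)-3-methoxyphenyl in the names below.

Step 1
Reactants: 1 4-(benzyloxy)-3-methoxybenzaldehyde (O-benzylvanillin); 2 vinylmagnesium bromide
Product: 3 rac-1-Ar-prop-2-en-1-ol
Conditions: THF, −78 → 0 °C; aq NH4Cl
Reagents that add atoms: none
Why: Grignard 1,2-addition of the vinyl nucleophile to the aromatic aldehyde; no selectivity is required because the carbinol centre is resolved in the next step.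

Step 2
Reactants: 3 rac-1-Ar-prop-2-en-1-ol
Product: 4 (S)-1-Ar-prop-2-en-1-ol
Conditions: immobilised Candida antarctica lipase B, vinyl acetate (3 equiv), tert-butyl methyl ether, 30 °C, run slightly beyond half conversion; chromatography on Et3N-deactivated silica
Reagents that add atoms: none
Why: Lipase-catalysed kinetic resolution by transesterification: with aryl as the large and vinyl as the medium substituent the enzyme should acetylate the (R)-alcohol and leave the (S)-enantiomer 4, and running slightly past half conversion raises the enantiopurity of the remaining alcohol. The neutral conditions spare the acid-labile, electron-rich benzylic allylic alcohol.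

Step 3
Reactants: 4 (S)-1-Ar-prop-2-en-1-ol; 5 acryloyl chloride (prop-2-enoyl chloride)
Product: 6 (S)-1-Ar-prop-2-en-1-yl prop-2-enoate
Conditions: iPr2NEt, CH2Cl2, −20 → 0 °C
Reagents that add atoms: none
Why: Base-mediated O-acylation with an acid chloride; the C–O bond of the stereocentre is not touched, so the configuration is kept.

Step 4
Reactants: 6 (S)-1-Ar-prop-2-en-1-yl prop-2-enoate
Product: 7 (S)-5-Ar-furan-2(5H)-one
Conditions: second-generation Grubbs catalyst RuCl2(=CHPh)(H2IMes)(PCy3) (5 mol %), CH2Cl2 (0.01 M), 40 °C
Reagents that add atoms: none
Why: Ring-closing metathesis of the allyl acrylate, driven by loss of ethene and formation of the conjugated five-membered lactone; the neutral conditions leave the acidic γ-hydrogen at C5 in place, so the (S)-configuration is kept.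

Step 5
Reactants: 8 (chloromethyl)dimethyl(propan-2-yloxy)silane
Product: 9 {[dimethyl(propan-2-yloxy)silyl]methyl}magnesium chloride
Conditions: Mg turnings, BrCH2CH2Br (cat.), THF, reflux then rt
Reagents that add atoms: magnesium, [Mg]
Why: Magnesium insertion into the C–Cl bond (Grignard formation); the hindered isopropoxy group on silicon is not attacked by the reagent at or below room temperature.

Step 6
Reactants: 7 (S)-5-Ar-furan-2(5H)-one; 9 {[dimethyl(propan-2-yloxy)silyl]methyl}magnesium chloride; 1 4-(benzyloxy)-3-methoxybenzaldehyde
Product: 11 (3R,4S,5S)-5-Ar-3-[Ar(hydroxy)methyl]-4-{[dimethyl(propan-2-yloxy)silyl]methyl}oxolan-2-one (carbinol epimers), via chloromagnesium enolate of the conjugate adduct 10 (not isolated)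
Conditions: CuI (1.1 equiv), 9 (2.2 equiv), THF, −30 °C; 7 added at −78 °C, −78 → −50 °C; 1 (1.3 equiv), −78 °C; AcOH in THF at −78 °C, then aq NH4Cl
Reagents that add atoms: none
Why: Two equivalents of 9 and CuI give a magnesium homocuprate of monovalent copper, a soft and weakly basic nucleophile that forms a π-complex with the enoate of 7 and transfers one silylmethyl group to the β-carbon through a trivalent copper intermediate and reductive elimination, leaving the chloromagnesium enolate 10. The closest known reaction type is organocuprate conjugate addition to 5-substituted furan-2(5H)-ones followed by aldol trapping of the enolate (three-component coupling). No ring closes; two C–C bonds form. The β-stereocentre (lactone C4, the future oxolane C3) is controlled by the γ-aryl group, which shields one face of the flat butenolide, so the copper reagent adds anti to it and fixes the 2,3-trans relationship of the target. The α-stereocentre is set by the new β-substituent, aldehyde 1 approaching the enolate anti to it through a closed six-membered transition state; this centre and the carbinol centre are provisional. The step needs 1,4- over 1,2-addition and addition over removal of the acidic γ-hydrogen, which would racemise C5 through the 2-oxyfuran. The cuprate, the addition of 7 to excess reagent at −78 °C and the absence of free Grignard reagent or of enolate beside unreacted 7 are meant to secure this. The cold acidic quench stops retro-aldol reaction and alkoxide exchange at silicon.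

Step 7
Reactants: 11 (3R,4S,5S)-5-Ar-3-[Ar(hydroxy)methyl]-4-{[dimethyl(propan-2-yloxy)silyl]methyl}oxolan-2-one
Product: 13 (3E,4S,5S)-5-Ar-3-(Ar-methylidene)-4-{[dimethyl(propan-2-yloxy)silyl]methyl}oxolan-2-one, via secondary benzylic methanesulfonate 12 (not isolated)
Conditions: crude 11, MsCl, Et3N, CH2Cl2, 0 °C; then 1,8-diazabicyclo[5.4.0]undec-7-ene (DBU), 0 °C → rt
Reagents that add atoms: none
Why: Sulfonylation of the aldol hydroxyl followed by E1cB elimination through the lactone enolate; the conjugated E-benzylidene lactone is expected. Both provisional stereocentres are erased while C4 and C5 are untouched.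

Step 8
Reactants: 13 (3E,4S,5S)-5-Ar-3-(Ar-methylidene)-4-{[dimethyl(propan-2-yloxy)silyl]methyl}oxolan-2-one
Product: 15 (3E,4S,5S)-5-Ar-3-(Ar-methylidene)-4-{[dimethyl(propan-2-yloxy)silyl]methyl}oxolan-2-yl acetate (anomers), via diisobutylaluminium hemiacetal 14 (not isolated)
Conditions: iBu2AlH (1.2 equiv), CH2Cl2, −78 °C; then pyridine, 4-(dimethylamino)pyridine, Ac2O, −78 → 0 °C
Reagents that add atoms: acetic anhydride, CC(=O)OC(C)=O
Why: One-pot reductive acetylation: iBu2AlH adds once to the lactone carbonyl (1,2-addition) and the stable aluminium hemiacetal 14 is acetylated in place. No free lactol, which could open to a hydroxy enal or exchange onto silicon, is formed.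

Step 9
Reactants: 15 (3E,4S,5S)-5-Ar-3-(Ar-methylidene)-4-{[dimethyl(propan-2-yloxy)silyl]methyl}oxolan-2-yl acetate
Product: 17 [(2S,3R,4E)-2-Ar-4-(Ar-methylidene)oxolan-3-yl]methanol, via isopropoxydimethylsilylmethyl oxolane 16 (not isolated)
Conditions: Et3SiH (3 equiv), BF3·OEt2 (1.5 equiv), CH2Cl2, −78 °C; aq NaHCO3, solvent exchange; then 30% H2O2, KF, KHCO3, THF/MeOH, rt
Reagents that add atoms: hydrogen peroxide, OO
Why: Ionic hydrogenation: BF3·OEt2 ionises the allylic acetal acetate to a conjugated oxocarbenium ion, which Et3SiH should reduce at the carbon next to oxygen (C5), where such ions are normally attacked. The crude silane 16 then undergoes Tamao oxidation (peroxide attack on fluoride-activated silicon and 1,2-shift of the CH2 group from Si to O), which turns the C–Si bond into C–OH whatever ligand exchange has occurred at silicon. No stereocentre is formed or touched.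

Step 10
Reactants: 17 [(2S,3R,4E)-2-Ar-4-(Ar-methylidene)oxolan-3-yl]methanol; 18 3-methylbutanoyl chloride (isovaleryl chloride)
Product: 19 [(2S,3R,4E)-2-Ar-4-(Ar-methylidene)oxolan-3-yl]methyl 3-methylbutanoate
Conditions: pyridine, 4-(dimethylamino)pyridine (cat.), CH2Cl2, 0 °C
Reagents that add atoms: none
Why: Acylation of the only free hydroxyl with an acid chloride under nucleophilic catalysis; both phenols are still benzyl ethers, so no chemoselectivity is asked of the step.

Step 11
Reactants: 19 [(2S,3R,4E)-2-Ar-4-(Ar-methylidene)oxolan-3-yl]methyl 3-methylbutanoate
Product: 20 [(2S,3R,4R)-2-(4-hydroxy-3-methoxyphenyl)-4-[(4-hydroxy-3-methoxyphenyl)methyl]oxolan-3-yl]methyl 3-methylbutanoate, (+)-9'-isovaleroxylariciresinol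
Conditions: H2 (1 atm), 10% Pd/C, EtOAc, rt, stopped when both benzyl ethers are cleaved
Reagents that add atoms: none
Why: Heterogeneous catalytic hydrogenation with concurrent hydrogenolysis of the two aryl benzyl ethers. Allylic 1,3-strain between the aryl group of the E-benzylidene and the C3 arm holds that arm pseudo-axial over one ring face, so hydrogen should reach C4 from the opposite face and place the new benzyl group cis to the C3 arm ((4R)). The ester arm has no free hydroxyl that could anchor the substrate to the metal on the wrong face.

## Compound list

1 | 4-(benzyloxy)-3-methoxybenzaldehyde (O-benzylvanillin) | COc1cc(C=O)ccc1OCc1ccccc1 | starting material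
2 | vinylmagnesium bromide | C=C[Mg]Br | starting material
3 | rac-1-[4-(benzyloxy)-3-methoxyphenyl]prop-2-en-1-ol | C=CC(O)c1ccc(OCc2ccccc2)c(OC)c1 | intermediate
4 | (S)-1-[4-(benzyloxy)-3-methoxyphenyl]prop-2-en-1-ol | C=C[C@H](O)c1ccc(OCc2ccccc2)c(OC)c1 | intermediate
5 | acryloyl chloride | C=CC(Cl)=O | starting material
6 | (S)-1-[4-(benzyloxy)-3-methoxyphenyl]prop-2-en-1-yl prop-2-enoate | C=C[C@H](OC(=O)C=C)c1ccc(OCc2ccccc2)c(OC)c1 | intermediate
7 | (S)-5-[4-(benzyloxy)-3-methoxyphenyl]furan-2(5H)-one | O=C1C=C[C@@H](c2ccc(OCc3ccccc3)c(OC)c2)O1 | intermediate
8 | (chloromethyl)dimethyl(propan-2-yloxy)silane | CC(C)O[Si](C)(C)CCl | starting material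
9 | {[dimethyl(propan-2-yloxy)silyl]methyl}magnesium chloride | CC(C)O[Si](C)(C)C[Mg]Cl | intermediate
10 | chloromagnesium enolate of (4S,5S)-5-[4-(benzyloxy)-3-methoxyphenyl]-4-{[dimethyl(propan-2-yloxy)silyl]methyl}oxolan-2-one | Cl[Mg]OC1=C[C@H](C[Si](C)(C)OC(C)C)[C@@H](c2ccc(OCc3ccccc3)c(OC)c2)O1 | intermediate
11 | (3R,4S,5S)-5-[4-(benzyloxy)-3-methoxyphenyl]-3-{[4-(benzyloxy)-3-methoxyphenyl](hydroxy)methyl}-4-{[dimethyl(propan-2-yloxy)silyl]methyl}oxolan-2-one, carbinol epimers | O=C1O[C@H](c2ccc(OCc3ccccc3)c(OC)c2)[C@@H](C[Si](C)(C)OC(C)C)[C@@H]1C(O)c4ccc(OCc5ccccc5)c(OC)c4 | intermediate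
12 | methanesulfonate of 11 at the carbinol oxygen | O=C1O[C@H](c2ccc(OCc3ccccc3)c(OC)c2)[C@@H](C[Si](C)(C)OC(C)C)[C@@H]1C(OS(C)(=O)=O)c4ccc(OCc5ccccc5)c(OC)c4 | intermediate
13 | (3E,4S,5S)-5-[4-(benzyloxy)-3-methoxyphenyl]-3-{[4-(benzyloxy)-3-methoxyphenyl]methylidene}-4-{[dimethyl(propan-2-yloxy)silyl]methyl}oxolan-2-one | O=C1O[C@H](c2ccc(OCc3ccccc3)c(OC)c2)[C@@H](C[Si](C)(C)OC(C)C)/C1=C\c4ccc(OCc5ccccc5)c(OC)c4 | intermediate
14 | bis(2-methylpropyl)aluminium (3E,4S,5S)-5-[4-(benzyloxy)-3-methoxyphenyl]-3-{[4-(benzyloxy)-3-methoxyphenyl]methylidene}-4-{[dimethyl(propan-2-yloxy)silyl]methyl}oxolan-2-olate | CC(C)C[Al](CC(C)C)OC1O[C@H](c2ccc(OCc3ccccc3)c(OC)c2)[C@@H](C[Si](C)(C)OC(C)C)/C1=C\c4ccc(OCc5ccccc5)c(OC)c4 | intermediate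
15 | (3E,4S,5S)-5-[4-(benzyloxy)-3-methoxyphenyl]-3-{[4-(benzyloxy)-3-methoxyphenyl]methylidene}-4-{[dimethyl(propan-2-yloxy)silyl]methyl}oxolan-2-yl acetate, anomers | CC(=O)OC1O[C@H](c2ccc(OCc3ccccc3)c(OC)c2)[C@@H](C[Si](C)(C)OC(C)C)/C1=C\c4ccc(OCc5ccccc5)c(OC)c4 | intermediate
16 | (2S,3S,4E)-2-[4-(benzyloxy)-3-methoxyphenyl]-4-{[4-(benzyloxy)-3-methoxyphenyl]methylidene}-3-{[dimethyl(propan-2-yloxy)silyl]methyl}oxolane | C1O[C@H](c2ccc(OCc3ccccc3)c(OC)c2)[C@@H](C[Si](C)(C)OC(C)C)/C1=C\c4ccc(OCc5ccccc5)c(OC)c4 | intermediate
17 | [(2S,3R,4E)-2-[4-(benzyloxy)-3-methoxyphenyl]-4-{[4-(benzyloxy)-3-methoxyphenyl]methylidene}oxolan-3-yl]methanol | C1O[C@H](c2ccc(OCc3ccccc3)c(OC)c2)[C@@H](CO)/C1=C\c4ccc(OCc5ccccc5)c(OC)c4 | intermediate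
18 | 3-methylbutanoyl chloride (isovaleryl chloride) | CC(C)CC(Cl)=O | starting material
19 | [(2S,3R,4E)-2-[4-(benzyloxy)-3-methoxyphenyl]-4-{[4-(benzyloxy)-3-methoxyphenyl]methylidene}oxolan-3-yl]methyl 3-methylbutanoate | C1O[C@H](c2ccc(OCc3ccccc3)c(OC)c2)[C@@H](COC(=O)CC(C)C)/C1=C\c4ccc(OCc5ccccc5)c(OC)c4 | intermediate
20 | [(2S,3R,4R)-2-(4-hydroxy-3-methoxyphenyl)-4-[(4-hydroxy-3-methoxyphenyl)methyl]oxolan-3-yl]methyl 3-methylbutanoate, (+)-9'-isovaleroxylariciresinol | COc1cc(C[C@H]2CO[C@H](c3ccc(O)c(OC)c3)[C@H]2COC(=O)CC(C)C)ccc1O | target

## Step count and least certain steps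

Total step count: 11. Longest linear sequence: 10 steps (steps 1–4 and 6–11, from 1 to 20); step 5 is a one-step side branch.

Step 6 (key step). The most likely failure is slow transfer of the α-silylalkyl group from copper, which would let proton abstraction at the acidic γ-position of 7 compete and erode the enantiopurity or stall the addition. After the aldol, retro-aldol reaction or attack of the aldolate oxygen on the alkoxysilane could also intervene if the quench is not cold. The fallback sets out from 7 and comes back at 11, with the two bond formations separated. Reagent 9 (1.5 equiv) is added to 7 with CuI (10 mol %) and Me3SiCl (2 equiv) in THF at −78 °C. In this chlorosilane-accelerated copper-catalysed conjugate addition the enolate is silylated as fast as it forms, so it never meets unreacted 7. This gives the trimethylsilyl ketene acetal {[(4S,5S)-5-Ar-4-{[dimethyl(propan-2-yloxy)silyl]methyl}-4,5-dihydrofuran-2-yl]oxy}trimethylsilane F1. Brief aqueous NH4Cl work-up hydrolyses it to the trans lactone (4S,5S)-5-Ar-4-{[dimethyl(propan-2-yloxy)silyl]methyl}oxolan-2-one F2. Deprotonation with LiN(iPr)2 in THF at −78 °C gives the lithium enolate F3, which adds to 1 anti to the C4 substituent and returns 11.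

Step 9. The most likely failure is hydride delivery to the benzylic end of the conjugated cation instead of C5, or ionisation of the activated C2–O1 bond by the Lewis acid with reductive ring opening. Alkoxy exchange at silicon is expected but harmless. The fallback sets out from 13 and comes back at 16, and forms no cation at C5. Lactone 13 is reduced with iBu2AlH (3 equiv, CH2Cl2, −78 → −20 °C) to the diol (1S,2S,3E)-1,4-bis-Ar-2-{[dimethyl(propan-2-yloxy)silyl]methyl}-3-(hydroxymethyl)but-3-en-1-ol F4, which is used at once. Mitsunobu cyclodehydration (PPh3, diisopropyl azodicarboxylate, THF, 0 °C) activates the primary allylic hydroxyl, and the benzylic hydroxyl closes the ring by SN2 displacement at the CH2 carbon (5-exo-tet) with C2 unchanged. This gives 16, which is oxidised as in the second stage of step 9.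

Step 11. The most likely failures are continued hydrogenolysis of the benzylic C2–O1 bond once the phenols are free, and palladium-induced migration of the double bond into the ring towards C3, which would erase that stereocentre; incomplete facial selectivity is a lesser risk. The fallback sets out from 19 and comes back at 20, dividing the reduction between two catalysts. H2 over Rh/Al2O3 in EtOAc should saturate the alkene from the same face without cleaving benzyl ethers and with little double-bond migration. This gives [(2S,3R,4R)-2-Ar-4-(Ar-methyl)oxolan-3-yl]methyl 3-methylbutanoate F5. Transfer hydrogenolysis (Pd/C, cyclohexa-1,4-diene, EtOH, rt) then removes only the two aryl benzyl ethers.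

Step 2. The most likely failure is insufficient discrimination by the enzyme between the aryl and vinyl groups, which would give material of low enantiopurity. The resolution also discards at least half of the material, and the alcohol can undergo allylic transposition on acidic silica. The fallback sets out from 1 and comes back at 4, replacing steps 1 and 2 by one enantioselective addition. Divinylzinc F6, made from 2 and ZnCl2, is added to 1 in toluene at 0 °C with a catalytic chiral β-amino alcohol ligand, for example (−)-3-exo-(dimethylamino)isoborneol. The ligand enantiomer is chosen so that the vinyl group is delivered to the Si face of the aldehyde, which gives the (S)-alcohol 4 directly.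

## Further compounds

F1 | step 6 | {[(4S,5S)-5-[4-(benzyloxy)-3-methoxyphenyl]-4-{[dimethyl(propan-2-yloxy)silyl]methyl}-4,5-dihydrofuran-2-yl]oxy}trimethylsilane | C[Si](C)(C)OC1=C[C@H](C[Si](C)(C)OC(C)C)[C@@H](c2ccc(OCc3ccccc3)c(OC)c2)O1
F2 | step 6 | (4S,5S)-5-[4-(benzyloxy)-3-methoxyphenyl]-4-{[dimethyl(propan-2-yloxy)silyl]methyl}oxolan-2-one | O=C1C[C@H](C[Si](C)(C)OC(C)C)[C@@H](c2ccc(OCc3ccccc3)c(OC)c2)O1
F3 | step 6 | lithium enolate of F2 | [Li]OC1=C[C@H](C[Si](C)(C)OC(C)C)[C@@H](c2ccc(OCc3ccccc3)c(OC)c2)O1
F4 | step 9 | (1S,2S,3E)-1,4-bis[4-(benzyloxy)-3-methoxyphenyl]-2-{[dimethyl(propan-2-yloxy)silyl]methyl}-3-(hydroxymethyl)but-3-en-1-ol | O[C@H](c1ccc(OCc2ccccc2)c(OC)c1)[C@@H](C[Si](C)(C)OC(C)C)/C(CO)=C\c3ccc(OCc4ccccc4)c(OC)c3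
F5 | step 11 | [(2S,3R,4R)-2-[4-(benzyloxy)-3-methoxyphenyl]-4-{[4-(benzyloxy)-3-methoxyphenyl]methyl}oxolan-3-yl]methyl 3-methylbutanoate | COc1cc(C[C@H]2CO[C@H](c3ccc(OCc4ccccc4)c(OC)c3)[C@H]2COC(=O)CC(C)C)ccc1OCc1ccccc1
F6 | step 2 | divinylzinc | C=C[Zn]C=C
A1 | alternative 1 | 5-bromoconiferyl alcohol | COc1cc(/C=C/CO)cc(Br)c1O
A2 | alternative 1 | 5,5'-dibromopinoresinol (formed as the racemate; the needed enantiomer is drawn) | COc1cc(cc(Br)c1O)[C@H]1OC[C@H]2[C@@H]1CO[C@@H]2c1cc(Br)c(O)c(OC)c1
A3 | alternative 1 | (+)-lariciresinol | COc1cc(C[C@H]2CO[C@H](c3ccc(O)c(OC)c3)[C@H]2CO)ccc1O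
A4 | alternative 2 | (5S)-5-{[(1S,2R,5S)-5-methyl-2-(propan-2-yl)cyclohexyl]oxy}furan-2(5H)-one (menthyloxy butenolide) | O=C1C=C[C@@H](O[C@H]2C[C@@H](C)CC[C@@H]2C(C)C)O1
A5 | alternative 2 | 1-(benzyloxy)-4-{chloro[(trimethylsilyl)methoxy]methyl}-2-methoxybenzene | COc1cc(C(Cl)OC[Si](C)(C)C)ccc1OCc1ccccc1
A6 | alternative 2 | 6-[4-(benzyloxy)-3-methoxyphenyl]-4-(menthyloxy)-3,7-dioxabicyclo[3.3.0]octan-2-one, cis-fused, aryl exo | COc1cc([C@H]2OC[C@H]3[C@@H]2C(=O)O[C@@H]3O[C@H]4C[C@@H](C)CC[C@@H]4C(C)C)ccc1OCc1ccccc1
A7 | alternative 3 | 1,3-dioxoisoindolin-2-yl (3S)-3-(allyloxy)-3-[4-(benzyloxy)-3-methoxyphenyl]-2-{[(4-methoxybenzyl)oxy]methyl}propanoate | C=CCO[C@H](c1ccc(OCc2ccccc2)c(OC)c1)C(COCc1ccc(OC)cc1)C(=O)ON1C(=O)c2ccccc2C1=O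
A8 | alternative 3 | 1-(benzyloxy)-4-iodo-2-methoxybenzene | COc1cc(I)ccc1OCc1ccccc1
A9 | alternative 3 | O,O'-dibenzyl-lariciresinol 4-methoxybenzyl ether | COc1cc(C[C@H]2CO[C@H](c3ccc(OCc4ccccc4)c(OC)c3)[C@H]2COCc2ccc(OC)cc2)ccc1OCc1ccccc1
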